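**Retrosynthetic overview**
1. Target 12 ⇒ cyclohexenyl nonaflate 11 + MeZnCl (Negishi) ⇒ silyl enol ether 10.
2. Key disconnection, aryl–C1 bond of 10 ⇒ enone 5 + aryl bromide 9. In the forward sense nickel and Et3SiCl turn the enone into a 1-silyloxyallyl nickel (a homoenolate equivalent), so its β-carbon couples with the aryl halide; this fixes the benzylic centre and the enol position together.
3. 5 ⇒ enal 2 + methyl vinyl ketone 3 (asymmetric dienamine Michael/aldol, i.e. Robinson annulation, sets the quaternary centre); 2 ⇒ osthol 1 (allylic oxidation).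
4. 9 ⇒ salicylaldehyde 6 + ylide 7 (Wittig/lactonisation).
5. Ring order: the coumarin of 1 is bought; the cyclohexenone ring (step 2) and the second coumarin lactone (step 3) are closed separately; no ring is formed after that.

Assumption: the sense of induction of the amine catalyst in step 2 cannot be predicted with certainty, so whichever pseudo-enantiomer delivers the (4S)-enone is used.

**Step 1**
Reactants: 1 osthol, 7-methoxy-8-(3-methylbut-2-en-1-yl)-2H-chromen-2-one
Product: 2 (E)-4-(7-methoxy-2-oxo-2H-chromen-8-yl)-2-methylbut-2-enal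
Conditions: SeO2 (1.5 equiv), 1,4-dioxane, 100 °C
Reagents that add atoms: selenium dioxide, O=[Se]=O
Why: Riley allylic oxidation (ene reaction then [2,3]-sigmatropic shift) attacks the (E)-methyl group at the more substituted end of the prenyl alkene and takes it to the (E)-enal, while lactone and aryl ether are inert; no stereocentre is formed.

**Step 2**
Reactants: 2 (E)-4-(7-methoxy-2-oxo-2H-chromen-8-yl)-2-methylbut-2-enal; 3 but-3-en-2-one (methyl vinyl ketone, 2 equiv)
Product: 5 (4S)-4-[(E)-2-(7-methoxy-2-oxo-2H-chromen-8-yl)ethenyl]-4-methylcyclohex-2-en-1-one, via keto-aldehyde Michael adduct 4 (not isolated)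
Conditions: 9-amino-9-deoxy-epi-quinidine or 9-amino-9-deoxy-epi-quinine (20 mol%, pseudo-enantiomer chosen for the (4S)-enone), TFA (40 mol%), PhMe, 25 °C; then TsOH·H2O (20 mol%), 80 °C
Reagents that add atoms: none
Why: Proposed new method: the chiral primary amine condenses with the α-branched enal and γ-deprotonation at the benzylic CH2 gives a dienamine, whose α-carbon adds to methyl vinyl ketone through an N–H···O=C organised six-membered (aza-ene-like) transition state that cannot reach the hindered γ-carbon, the catalyst shielding one face to set the quaternary (S)-centre and leaving the new alkene (E) and conjugated to the coumarin, after which acid closes the ring by aldol condensation with loss of water (Robinson annulation); the closest known reactions are primary-amine-catalysed asymmetric Michael/Robinson annulations of α-branched aldehydes with vinyl ketones and the α-alkylation of Stork dienamines.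

**Step 3**
Reactants: 6 5-bromo-2-hydroxy-4-methoxybenzaldehyde; 7 ethyl (triphenylphosphoranylidene)acetate
Product: 9 6-bromo-7-methoxy-2H-chromen-2-one, via ethyl hydroxycinnamate 8 (not isolated)
Conditions: PhNEt2, 210 °C
Reagents that add atoms: none
Why: Wittig olefination of the salicylaldehyde gives the hydroxycinnamate, which at 210 °C isomerises about the C=C bond and lactonises with loss of ethanol (standard coumarin synthesis); no stereocentre is formed.

**Step 4**
Reactants: 5 (4S)-4-[(E)-2-(7-methoxy-2-oxo-2H-chromen-8-yl)ethenyl]-4-methylcyclohex-2-en-1-one; 9 6-bromo-7-methoxy-2H-chromen-2-one (1.3 equiv)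
Product: 10 triethyl({(3S,4S)-3-(7-methoxy-2-oxo-2H-chromen-6-yl)-4-[(E)-2-(7-methoxy-2-oxo-2H-chromen-8-yl)ethenyl]-4-methylcyclohex-1-en-1-yl}oxy)silane
Conditions: NiCl2(MeOCH2CH2OMe) (10 mol%), neocuproine (10 mol%), Mn powder (2 equiv), Et3SiCl (1.5 equiv), DMF, 40 °C
Reagents that add atoms: chlorotriethylsilane, CC[Si](Cl)(CC)CC
Why: Key step, a nickel-catalysed reductive conjugate arylation (cross-electrophile coupling): zerovalent nickel and Et3SiCl convert the enone into a 1-silyloxyallyl nickel, a homoenolate equivalent whose β-carbon then couples with the aryl bromide, so two electrophilic carbons are joined and the enol double bond is fixed on the side of the new benzylic carbon; that centre is set by substrate control, because nickel binds the enone face on which the neighbouring styryl alkene can chelate (skipped-diene complex) and the carbon–carbon reductive elimination is suprafacial, placing the aryl group cis to the styryl group and trans to methyl (3S).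

**Step 5**
Reactants: 10 triethylsilyl enol ether from step 4
Product: 11 (3S,4S)-3-(7-methoxy-2-oxo-2H-chromen-6-yl)-4-[(E)-2-(7-methoxy-2-oxo-2H-chromen-8-yl)ethenyl]-4-methylcyclohex-1-en-1-yl nonafluorobutane-1-sulfonate
Conditions: n-C4F9SO2F (1.5 equiv), Bu4N[Ph3SiF2] (10 mol%), THF, 0 → 25 °C
Reagents that add atoms: nonafluorobutane-1-sulfonyl fluoride, FS(=O)(=O)C(F)(F)C(F)(F)C(F)(F)C(F)(F)F
Why: Fluoride-catalysed desilylation–sulfonylation of a silyl enol ether (alkenyl nonaflate formation): the fluoride released by each sulfonylation cleaves the next Si–O bond, so the enolate is trapped as it forms and the double bond stays between C1 and C2 of the ring; both stereocentres are untouched.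

**Step 6**
Reactants: 11 alkenyl nonaflate from step 5
Product: 12 7-methoxy-6-{(1S,6S)-6-[(E)-2-(7-methoxy-2-oxo-2H-chromen-8-yl)ethenyl]-3,6-dimethylcyclohex-2-en-1-yl}-2H-chromen-2-one (target)
Conditions: MeZnCl (2 equiv), Pd(PPh3)4 (5 mol%), THF, 50 °C
Reagents that add atoms: methylzinc chloride, C[Zn]Cl
Why: Negishi cross-coupling: oxidative addition of zerovalent palladium into the alkenyl nonaflate, transmetalation from MeZnCl and reductive elimination place the methyl group on the existing double bond; organozinc reagents do not attack the lactones and no stereocentre is affected.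

**Compound list**
1 | osthol, 7-methoxy-8-(3-methylbut-2-en-1-yl)-2H-chromen-2-one | CC(C)=CCc1c(OC)ccc2ccc(=O)oc12 | starting material
2 | (E)-4-(7-methoxy-2-oxo-2H-chromen-8-yl)-2-methylbut-2-enal | O=C/C(C)=C/Cc1c(OC)ccc2ccc(=O)oc12 | intermediate
3 | but-3-en-2-one (methyl vinyl ketone) | CC(=O)C=C | starting material
4 | (2S)-2-[(E)-2-(7-methoxy-2-oxo-2H-chromen-8-yl)ethenyl]-2-methyl-5-oxohexanal | O=C[C@](C)(/C=C/c1c(OC)ccc2ccc(=O)oc12)CCC(C)=O | intermediate
5 | (4S)-4-[(E)-2-(7-methoxy-2-oxo-2H-chromen-8-yl)ethenyl]-4-methylcyclohex-2-en-1-one | O=C1C=C[C@](C)(/C=C/c2c(OC)ccc3ccc(=O)oc23)CC1 | intermediate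
6 | 5-bromo-2-hydroxy-4-methoxybenzaldehyde | O=Cc1cc(Br)c(OC)cc1O | starting material
7 | ethyl (triphenylphosphoranylidene)acetate | CCOC(=O)C=P(c1ccccc1)(c1ccccc1)c1ccccc1 | starting material
8 | ethyl (E)-3-(5-bromo-2-hydroxy-4-methoxyphenyl)prop-2-enoate | CCOC(=O)/C=C/c1cc(Br)c(OC)cc1O | intermediate
9 | 6-bromo-7-methoxy-2H-chromen-2-one | COc1cc2oc(=O)ccc2cc1Br | intermediate
10 | triethyl({(3S,4S)-3-(7-methoxy-2-oxo-2H-chromen-6-yl)-4-[(E)-2-(7-methoxy-2-oxo-2H-chromen-8-yl)ethenyl]-4-methylcyclohex-1-en-1-yl}oxy)silane | COc1cc2oc(=O)ccc2cc1[C@H]1C=C(O[Si](CC)(CC)CC)CC[C@@]1(C)/C=C/c1c(OC)ccc2ccc(=O)oc12 | intermediate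
11 | (3S,4S)-3-(7-methoxy-2-oxo-2H-chromen-6-yl)-4-[(E)-2-(7-methoxy-2-oxo-2H-chromen-8-yl)ethenyl]-4-methylcyclohex-1-en-1-yl nonafluorobutane-1-sulfonate | COc1cc2oc(=O)ccc2cc1[C@H]1C=C(OS(=O)(=O)C(F)(F)C(F)(F)C(F)(F)C(F)(F)F)CC[C@@]1(C)/C=C/c1c(OC)ccc2ccc(=O)oc12 | intermediate
12 | 7-methoxy-6-{(1S,6S)-6-[(E)-2-(7-methoxy-2-oxo-2H-chromen-8-yl)ethenyl]-3,6-dimethylcyclohex-2-en-1-yl}-2H-chromen-2-one | COc1cc2oc(=O)ccc2cc1[C@H]1C=C(C)CC[C@@]1(C)/C=C/c1c(OC)ccc2ccc(=O)oc12 | target

**Totals**
Total step count: 6. Longest linear sequence: 5 steps (1 → 2 → 5 → 10 → 11 → 12).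

**Three steps most likely to fail**

Step 4 is the largest risk. The β-carbon is neopentyl, the aryl bromide is ortho-substituted, the coumarin enoates might compete for nickel, and the facial selectivity rests on a chelation argument that steric control alone would not guarantee. The fallback sets out from 5 and 9 and replaces the cross-electrophile coupling by a catalyst-controlled addition of a nucleophilic aryl metal. Bromide 9 is converted with Zn dust and CoBr2 (10 mol%) in MeCN into (7-methoxy-2-oxo-2H-chromen-6-yl)zinc bromide F1. F1 is added to 5 with [RhCl{(R)-BINAP}]2 (or the (S)-ligand, whichever is matched to the 3S outcome) and Me3SiCl in THF at 20 °C. This gives the trimethylsilyl enol ether F2, with the same enol regiochemistry and the face chosen by the ligand. F2 is sulfonylated under the conditions of step 5, and the fallback comes back to the route at 11.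

Step 2 is the second risk, because the dienamine could react at its γ-carbon and the enantioselectivity for an α-methyl, α-alkenyl donor is unproven. The fallback sets out from 2 and 3 and sets the quaternary centre by desymmetrisation instead. The potassium dienolate of 2 (KOtBu, 10 mol%, tBuOH/THF, 0 °C; extended enolates alkylate at the α-carbon) adds to 3 to give racemic 2-[(E)-2-(7-methoxy-2-oxo-2H-chromen-8-yl)ethenyl]-2-methyl-5-oxohexanal F3. F3 is cyclised without isolation (TsOH·H2O, PhMe, 80 °C) to the racemic enone F4. Dehydrogenation with 2-iodoxybenzoic acid in DMSO at 80 °C gives the achiral 4-[(E)-2-(7-methoxy-2-oxo-2H-chromen-8-yl)ethenyl]-4-methylcyclohexa-2,5-dien-1-one F5. Enantioselective conjugate hydrosilylation of one of its two enantiotopic enone units with Rh(OAc)2(H2O)(iPr-Phebox) (2 mol%) and (EtO)2MeSiH in PhMe at 50 °C gives the silyl dienol ether F6; the selectivity for the dienone over the coumarin enoates would have to be checked. Mild aqueous acid hydrolyses F6, and the fallback comes back to the route at 5.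

Step 5 is the third risk: the triethylsilyl group may cleave slowly, and a free enolate could be protonated or could move the double bond. The fallback sets out from 5 and avoids any enol sulfonate. MeTi(OiPr)3 in THF at 0 °C adds chemoselectively to the ketone of 5 to give the tertiary allylic alcohol (4S)-4-[(E)-2-(7-methoxy-2-oxo-2H-chromen-8-yl)ethenyl]-1,4-dimethylcyclohex-2-en-1-ol F7 (both carbinol epimers). Ac2O with Sc(OTf)3 (5 mol%) in MeCN converts F7 into the tertiary allylic acetate F8. Nickel-catalysed reductive allylic arylation of F8 with 9 (NiCl2(MeOCH2CH2OMe) 10 mol%, 2,2':6',2''-terpyridine, Zn dust, DMF, 40 °C) goes through a π-allyl nickel common to both epimers. The aryl group joins the less substituted allyl terminus, which leaves the double bond on the methyl-bearing carbon, and the fallback comes back to the route at 12; the cis/trans ratio at the new centre would have to be checked.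

**Further compounds**
F1 | step 4 | (7-methoxy-2-oxo-2H-chromen-6-yl)zinc bromide | COc1cc2oc(=O)ccc2cc1[Zn]Br
F2 | step 4 | trimethyl({(3S,4S)-3-(7-methoxy-2-oxo-2H-chromen-6-yl)-4-[(E)-2-(7-methoxy-2-oxo-2H-chromen-8-yl)ethenyl]-4-methylcyclohex-1-en-1-yl}oxy)silane | COc1cc2oc(=O)ccc2cc1[C@H]1C=C(O[Si](C)(C)C)CC[C@@]1(C)/C=C/c1c(OC)ccc2ccc(=O)oc12
F3 | step 2 | racemic 2-[(E)-2-(7-methoxy-2-oxo-2H-chromen-8-yl)ethenyl]-2-methyl-5-oxohexanal | O=CC(C)(/C=C/c1c(OC)ccc2ccc(=O)oc12)CCC(C)=O
F4 | step 2 | racemic 4-[(E)-2-(7-methoxy-2-oxo-2H-chromen-8-yl)ethenyl]-4-methylcyclohex-2-en-1-one | O=C1C=CC(C)(/C=C/c2c(OC)ccc3ccc(=O)oc23)CC1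
F5 | step 2 | 4-[(E)-2-(7-methoxy-2-oxo-2H-chromen-8-yl)ethenyl]-4-methylcyclohexa-2,5-dien-1-one | O=C1C=CC(C)(/C=C/c2c(OC)ccc3ccc(=O)oc23)C=C1
F6 | step 2 | diethoxy(methyl)({(4S)-4-[(E)-2-(7-methoxy-2-oxo-2H-chromen-8-yl)ethenyl]-4-methylcyclohexa-1,5-dien-1-yl}oxy)silane | CCO[Si](C)(OCC)OC1=CC[C@@](C)(/C=C/c2c(OC)ccc3ccc(=O)oc23)C=C1
F7 | step 5 | (4S)-4-[(E)-2-(7-methoxy-2-oxo-2H-chromen-8-yl)ethenyl]-1,4-dimethylcyclohex-2-en-1-ol | CC1(O)C=C[C@](C)(/C=C/c2c(OC)ccc3ccc(=O)oc23)CC1
F8 | step 5 | (4S)-4-[(E)-2-(7-methoxy-2-oxo-2H-chromen-8-yl)ethenyl]-1,4-dimethylcyclohex-2-en-1-yl acetate | CC(=O)OC1(C)C=C[C@](C)(/C=C/c2c(OC)ccc3ccc(=O)oc23)CC1
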